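**Retrosynthetic overview**

- The strategy rests on the C6–C1'' bond that joins the acid-labile (2E,6E)-farnesyl chain to ring A. C6 (between 5-OH and 7-OH) and C8 (between 7-OH and O1) are almost equally nucleophilic, and ring C opens at C2–O1 under base.
- This bond is cut last: free (2S)-5,7,3',5'-tetrahydroxyflavanone plus (2E,6E)-farnesyl diphosphate, joined by a soluble aromatic prenyltransferase at neutral pH with no protecting groups.
- The flavanone is cut at C2–C1': enantioselective palladium-catalysed conjugate arylation of 5,7-bis(benzyloxy)chromone with 3,5-bis(benzyloxy)phenylboronic acid sets C2, then hydrogenolysis frees the phenols.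
- The chromone comes from 2,4,6-trihydroxyacetophenone (bis-benzylation, enaminone, acid ring closure); the diphosphate comes from (2E,6E)-farnesol through the bromide.
- Ring order: ring A is bought, ring C is closed in step 2, ring B is attached in step 3, and the key step closes no ring.

Key step: step 7

**Remarks on the chemistry (assumptions)**

- Step 3: (R)-t-BuPyOx is taken as the ligand hand that gives (2S), by transfer of the facial sense this catalyst shows with carbocyclic enones. If a first run showed the opposite sense, the ligand antipode would be used.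
- Step 7: the enzyme is taken to be the magnesium-dependent soluble prenyltransferase NphB (Streptomyces sp. CL190) or an active-site variant of it, picked in a small analytical screen for C6 selectivity with the farnesyl donor before the preparative run.

**Route**

Step 1
Reactants: 1 2,4,6-trihydroxyacetophenone
Product: 2 1-[2,4-bis(benzyloxy)-6-hydroxyphenyl]ethan-1-one
Conditions: BnBr (2.1 equiv), K2CO3 (2.2 equiv), DMF, 0 °C to rt
Reagents that add atoms: benzyl bromide, BrCc1ccccc1
Why: Williamson etherification, in which the para-OH and one ortho-OH are alkylated while the remaining ortho-OH stays locked in a hydrogen bond to the acetyl carbonyl and should be left free when two equivalents of benzyl bromide are used.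

Step 2
Reactants: 2 1-[2,4-bis(benzyloxy)-6-hydroxyphenyl]ethan-1-one
Product: 4 5,7-bis(benzyloxy)-4H-chromen-4-one, via enaminone 3 (not isolated)
Conditions: Me2NCH(OMe)2 (3 equiv), toluene, 95 °C; evaporate; conc. HCl, CH2Cl2, 40 °C; aq NaHCO3 work-up
Reagents that add atoms: N,N-dimethylformamide dimethyl acetal, COC(OC)N(C)C
Why: Condensation of the methyl ketone with the amide acetal gives the vinylogous amide, and acid then drives intramolecular oxa-Michael addition of the free ortho-OH and loss of dimethylamine (enaminone route to chromones), closing ring C as the pyranone while the aryl benzyl ethers tolerate the brief exposure to aqueous HCl.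

Step 3
Reactants: 4 5,7-bis(benzyloxy)-4H-chromen-4-one; 5 3,5-bis(benzyloxy)phenylboronic acid (2 equiv)
Product: 6 (2S)-5,7-bis(benzyloxy)-2-[3,5-bis(benzyloxy)phenyl]chroman-4-one
Conditions: Pd(OCOCF3)2 (10 mol %), (R)-t-BuPyOx (12 mol %), NH4PF6 (30 mol %), H2O (5 equiv), ClCH2CH2Cl, 60 °C
Reagents that add atoms: none
Why: Palladium-catalysed asymmetric conjugate addition of an arylboronic acid, by transmetalation to the cationic divalent palladium–pyridine-oxazoline complex, enantioselective insertion of C2=C3 into the aryl–palladium bond and protonolysis of the palladium enolate by water, with the tert-butyl group of the (R)-ligand shielding one face so that the aryl group should arrive on the face that makes C2 (S).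

Step 4
Reactants: 6 (2S)-5,7-bis(benzyloxy)-2-[3,5-bis(benzyloxy)phenyl]chroman-4-one
Product: 7 (2S)-5,7-dihydroxy-2-(3,5-dihydroxyphenyl)chroman-4-one
Conditions: H2 (1 atm), 10% Pd/C, EtOAc–MeOH 1:1, rt, stopped at full debenzylation
Reagents that add atoms: none
Why: Heterogeneous hydrogenolysis of the four aryl benzyl ethers under neutral conditions, which contain no base to open ring C at C2–O1 and should leave the hydrogen-bonded C4 ketone alone, at a stage where no olefin is present.

Step 5
Reactants: 8 (2E,6E)-farnesol
Product: 9 (2E,6E)-farnesyl bromide
Conditions: PBr3 (0.4 equiv), Et2O, −10 to 0 °C; used crude at once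
Reagents that add atoms: phosphorus tribromide, BrP(Br)Br
Why: Bromination of a primary allylic alcohol with PBr3 through the phosphite ester (SN2 displacement) at low temperature, which should keep both trisubstituted olefins E and avoid allylic transposition.

Step 6
Reactants: 9 (2E,6E)-farnesyl bromide
Product: 11 tris(ammonium) (2E,6E)-farnesyl diphosphate, via bis(tetrabutylammonium) farnesyl hydrogen diphosphate 10 (not isolated)
Conditions: (n-Bu4N)3HP2O7 (2 equiv), MeCN, rt; then Dowex 50W-X8 (NH4+ form), 25 mM NH4HCO3 in 2% i-PrOH–H2O; lyophilise; cellulose chromatography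
Reagents that add atoms: tris(tetrabutylammonium) hydrogen diphosphate, OP(=O)([O-])OP(=O)([O-])[O-].CCCC[N+](CCCC)(CCCC)CCCC.CCCC[N+](CCCC)(CCCC)CCCC.CCCC[N+](CCCC)(CCCC)CCCC; ammonium hydrogen carbonate, [NH4+].OC([O-])=O
Why: SN2 displacement of the primary allylic bromide by the lipophilic diphosphate trianion in dry acetonitrile, followed by cation exchange to the water-soluble ammonium salt, is the standard entry to allylic diphosphates and does not touch the olefin geometry.

Step 7
Reactants: 7 (2S)-5,7-dihydroxy-2-(3,5-dihydroxyphenyl)chroman-4-one; 11 tris(ammonium) (2E,6E)-farnesyl diphosphate (1.5 equiv)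
Product: 12 (2S)-6-[(2E,6E)-3,7,11-trimethyldodeca-2,6,10-trien-1-yl]-5,7-dihydroxy-2-(3,5-dihydroxyphenyl)chroman-4-one
Conditions: NphB prenyltransferase (variant selected for C6 selectivity, about 2 mol %), MgCl2 (5 mM), HEPES buffer (50 mM, pH 7.2), 5% DMSO, 7 at 2 mM, 30 °C, 16 h; EtOAc extraction; chromatography
Reagents that add atoms: none
Why: The enzyme binds the diphosphate of 11 through the magnesium ion and basic residues and ionises the C1''–O bond to a tight farnesyl cation–diphosphate pair held over ring A of the bound flavanone; C6 attacks C1'' and an active-site base removes the C6 proton from the arenium intermediate, so the step is an enzyme-templated Friedel–Crafts alkylation. The closest known reaction is the C6 prenylation and geranylation of 5,7-dihydroxyflavanones by soluble ABBA-fold and fungal indole-type prenyltransferases, several of which also accept farnesyl diphosphate. No ring is closed and no stereocentre is made; C2 should be carried through unchanged because at pH 7.2 and 30 °C retro-oxa-Michael opening of ring C is slow, and the product would be checked on a chiral column. The selectivity needed is C6 over C8 and over O7, and C1'' over C3'' of the donor with the 2'',3''-olefin kept E; the substrate gives almost no bias between C6 and C8, so the binding pose, with ring B and the C4 carbonyl/5-OH pair anchoring the acceptor so that C6 lies nearest C1'', must secure it, which is why the variant is chosen in an analytical screen first. Free phenols are needed for binding and activation, so no protecting group is carried into this step, and the neutral aqueous medium avoids the cation–olefin cyclisation that a Lewis acid would cause in the triene.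

**Compound list**

1 | 2,4,6-trihydroxyacetophenone | CC(=O)c1c(O)cc(O)cc1O | starting material
2 | 1-[2,4-bis(benzyloxy)-6-hydroxyphenyl]ethan-1-one | CC(=O)c1c(O)cc(OCc2ccccc2)cc1OCc1ccccc1 | intermediate
3 | (E)-1-[2,4-bis(benzyloxy)-6-hydroxyphenyl]-3-(dimethylamino)prop-2-en-1-one | CN(C)/C=C/C(=O)c1c(O)cc(OCc2ccccc2)cc1OCc1ccccc1 | intermediate (not isolated)
4 | 5,7-bis(benzyloxy)-4H-chromen-4-one | O=c1ccoc2cc(OCc3ccccc3)cc(OCc3ccccc3)c12 | intermediate
5 | 3,5-bis(benzyloxy)phenylboronic acid | OB(O)c1cc(OCc2ccccc2)cc(OCc2ccccc2)c1 | starting material
6 | (2S)-5,7-bis(benzyloxy)-2-[3,5-bis(benzyloxy)phenyl]chroman-4-one | O=C1C[C@@H](c2cc(OCc3ccccc3)cc(OCc3ccccc3)c2)Oc2cc(OCc3ccccc3)cc(OCc3ccccc3)c12 | intermediate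
7 | (2S)-5,7-dihydroxy-2-(3,5-dihydroxyphenyl)chroman-4-one | O=C1C[C@@H](c2cc(O)cc(O)c2)Oc2cc(O)cc(O)c12 | intermediate
8 | (2E,6E)-farnesol | CC(C)=CCC/C(C)=C/CC/C(C)=C/CO | starting material
9 | (2E,6E)-farnesyl bromide | CC(C)=CCC/C(C)=C/CC/C(C)=C/CBr | intermediate
10 | bis(tetrabutylammonium) (2E,6E)-farnesyl hydrogen diphosphate | CC(C)=CCC/C(C)=C/CC/C(C)=C/COP(=O)([O-])OP(=O)(O)[O-].CCCC[N+](CCCC)(CCCC)CCCC.CCCC[N+](CCCC)(CCCC)CCCC | intermediate (not isolated)
11 | tris(ammonium) (2E,6E)-farnesyl diphosphate | CC(C)=CCC/C(C)=C/CC/C(C)=C/COP(=O)([O-])OP(=O)([O-])[O-].[NH4+].[NH4+].[NH4+] | intermediate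
12 | (2S)-6-[(2E,6E)-farnesyl]-5,7-dihydroxy-2-(3,5-dihydroxyphenyl)chroman-4-one | CC(C)=CCC/C(C)=C/CC/C(C)=C/Cc1c(O)cc2c(c1O)C(=O)C[C@@H](c1cc(O)cc(O)c1)O2 | target

**Step count**

Total: 7 steps. Longest linear sequence: 5 steps (steps 1, 2, 3, 4 and 7 from 2,4,6-trihydroxyacetophenone); the donor branch is steps 5 and 6.

**Steps most likely to fail**

1. Step 7. The farnesyl group may be delivered to C8 or to O7 instead of C6, turnover with the fifteen-carbon donor may be slow while the diphosphate hydrolyses, and C2 may slowly epimerise in buffer. The fallback drops the enzyme for a non-enzymatic Friedel–Crafts alkylation. It sets out from flavanone 7 and farnesol 8, treated with BF3·OEt2 in dioxane at rt and stopped at partial conversion. Acid keeps ring C closed, so C2 should not epimerise. The price is a mixture of C6 and C8 alkylation and some cyclised side chain, from which the C6 isomer would be taken by preparative reversed-phase HPLC. The path comes back to the route at 12 itself and makes no new compound (F0).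

2. Step 3. Insertion into the electron-rich 5,7-dialkoxychromone may be slow, so that protodeboronation and homocoupling of 5 take over, or facial selectivity may be poor. The fallback builds ring C by oxa-Michael closure and resolves. It sets out from acetophenone 2. Claisen–Schmidt condensation with commercial 3,5-bis(benzyloxy)benzaldehyde (O=Cc1cc(OCc2ccccc2)cc(OCc2ccccc2)c1; KOH, EtOH, rt) should give (E)-1-[2,4-bis(benzyloxy)-6-hydroxyphenyl]-3-[3,5-bis(benzyloxy)phenyl]prop-2-en-1-one F1. NaOAc in refluxing EtOH should close it to racemic 5,7-bis(benzyloxy)-2-[3,5-bis(benzyloxy)phenyl]chroman-4-one F2. Preparative HPLC on an amylose-based chiral phase would give the (2S) enantiomer, which is 6, where the path rejoins the route. The other enantiomer could be recycled through the chalcone with base.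

3. Step 6. The allylic bromide may ionise, hydrolyse or eliminate before displacement, and the amphiphilic salt may be lost in ion exchange and chromatography. The fallback phosphorylates the alcohol directly. It sets out from farnesol 8, treated with trichloroacetonitrile and bis(triethylammonium) hydrogen phosphate in MeCN at 37 °C. The reaction passes through (2E,6E)-farnesyl monophosphate F3, which is phosphorylated again in the same flask. Silica chromatography in i-PrOH/conc. aqueous NH3/H2O would separate mono-, di- and triphosphate. The diphosphate fraction is the ammonium salt 11, where the path rejoins the route.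

**Further compounds**

F0 | step 7 | none | none
F1 | step 3 | (E)-1-[2,4-bis(benzyloxy)-6-hydroxyphenyl]-3-[3,5-bis(benzyloxy)phenyl]prop-2-en-1-one | O=C(/C=C/c1cc(OCc2ccccc2)cc(OCc2ccccc2)c1)c1c(O)cc(OCc2ccccc2)cc1OCc1ccccc1
F2 | step 3 | racemic 5,7-bis(benzyloxy)-2-[3,5-bis(benzyloxy)phenyl]chroman-4-one | O=C1CC(c2cc(OCc3ccccc3)cc(OCc3ccccc3)c2)Oc2cc(OCc3ccccc3)cc(OCc3ccccc3)c12
F3 | step 6 | (2E,6E)-farnesyl monophosphate | CC(C)=CCC/C(C)=C/CC/C(C)=C/COP(=O)(O)O
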